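Numbering: the ten-membered carbocycle is C1–C10 (C1 epoxide carbon with CH3, C2 epoxide CH, C3 carbinol, C4(CH3)=C5, C6 lactone O–CH, C7 ring fusion, C8 angelate carbinol, C9 and C10 CH2). The lactone adds C11 (alpha carbon), C12 (C=O) and C13 (=CH2).
Retrosynthetic cuts, in order: epoxide O from C1/C2; acyl–O bond of the C8 angelate; C11=C13; C9–C10 (opens the carbocycle); C1=C10; C2=C3; C8–C9; O–C12 of the lactone; C6–C7.
Enabling feature: without the epoxide oxygen, C3(OH)–C2=C1(CH3)–C10 is what 1,4-opening of a C2–C3 oxirane bearing an isopropenyl group (C1, its CH3, C10) leaves behind. C9 lies next to oxygenated C8, so a C8 ketone plus a C9 sulfonyl group turn it into a soft carbanion that closes the ten-membered ring onto C10.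
Forward order: a C3–C6 Z-enal and a succinate thioimide are joined at C6–C7, and C9 arrives with the sulfone. The gamma-lactone ring closes first, the chain then grows by C2/C1 (HWE) and C10 (Wittig), the carbocycle closes in step 17, and the oxirane ring comes last.
Stereochemistry: C6/C7 come from an auxiliary-controlled anti aldol (anti becomes the cis lactone). C3 comes from a catalytic asymmetric enone epoxidation and is kept through the palladium step. C8 comes from a CBS reduction, and C1/C2 from C3–OH-directed epoxidation. Z C4=C5 comes from the ring of citraconic anhydride, Z C1=C2 from the ring closure, and the angelate geometry from angelic acid.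

Key step: step 17

Remark 1: the MgBr2-catalysed anti aldol of N-acylthiazolidinethiones is taken to run through the unchelated Z-enolate, so the (S)-auxiliary gives 7S (same enolate face as in its boron syn aldol) and 6S; were the sense opposite, the enantiomeric auxiliary would be used.
Remark 2: from step 9 to step 15 the carbinol C8 is an unseparated mixture of epimers, so the SMILES carry no descriptor there; step 16 removes the centre.

Step 1
Reactants: 1 citraconic anhydride
Product: 2 4-methylfuran-2(5H)-one
Conditions: LiAlH4 (0.55 equiv), THF, −78 → 0 °C; 2 M HCl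
Reagents that add atoms: none
Why: Regioselective hydride reduction of an unsymmetrical cyclic anhydride, in which the methyl group is in vinylogous conjugation with the remote carbonyl and deactivates it, so the small hydride should attack the carbonyl next to C4 and acid closes the hydroxy acid to the butenolide whose ring fixes Z C4=C5 (any 3-methyl isomer is removed by distillation).

Step 2
Reactants: 2 4-methylfuran-2(5H)-one
Product: 3 (Z)-4-hydroxy-N-methoxy-N,3-dimethylbut-2-enamide
Conditions: MeNH(OMe)·HCl, AlMe3, CH2Cl2, 0 → 23 °C; aq potassium sodium tartrate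
Reagents that add atoms: N,O-dimethylhydroxylamine hydrochloride, CNOC.Cl
Why: Weinreb aminolysis of a lactone with the aluminium amide opens the ring at the acyl carbon without touching the alkene, so the cis relation of C3 and C6 is carried over.

Step 3
Reactants: 3 (Z)-4-hydroxy-N-methoxy-N,3-dimethylbut-2-enamide
Product: 4 (Z)-4-(tert-butyldimethylsilyloxy)-N-methoxy-N,3-dimethylbut-2-enamide
Conditions: t-BuMe2SiCl, imidazole, CH2Cl2, 0 → 23 °C (crude 3)
Reagents that add atoms: tert-butyldimethylsilyl chloride, CC(C)(C)[Si](C)(C)Cl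
Why: Standard silylation of a primary alcohol, run on the crude amide so that relactonisation has no time to occur.

Step 4
Reactants: 4 (Z)-4-(tert-butyldimethylsilyloxy)-N-methoxy-N,3-dimethylbut-2-enamide
Product: 5 (Z)-4-(tert-butyldimethylsilyloxy)-3-methylbut-2-enal (C6 aldehyde, C3–OSi)
Conditions: i-Bu2AlH (1.2 equiv), THF, −78 °C; aq potassium sodium tartrate
Reagents that add atoms: none
Why: Reduction of a Weinreb amide stops at the chelated tetrahedral intermediate, which releases the enal only on cold work-up and so avoids over-reduction and Z to E isomerisation.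

Step 5
Reactants: 6 (S)-4-benzyl-1,3-thiazolidine-2-thione; 7 methyl 4-chloro-4-oxobutanoate
Product: 8 methyl 4-[(4S)-4-benzyl-2-thioxo-1,3-thiazolidin-3-yl]-4-oxobutanoate
Conditions: Et3N, CH2Cl2, 0 → 23 °C
Reagents that add atoms: none
Why: N-acylation of the thiazolidinethione with an acid chloride gives a thioimide that serves as chiral controller in step 6 and as acyl donor in step 7.

Step 6
Reactants: 8 succinate thioimide; 5 Z-enal
Product: 9 (6S,7S)-anti aldol adduct (C8 thioimide, C12 methyl ester, C6–OSiMe3, C3–OSi(t-Bu)Me2, 4Z)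
Conditions: MgBr2·OEt2 (0.2 equiv), Et3N (2 equiv), Me3SiCl (1.5 equiv), EtOAc, 23 °C
Reagents that add atoms: chlorotrimethylsilane, C[Si](C)(C)Cl
Why: MgBr2-catalysed silylative anti aldol of an N-acylthiazolidinethione with an unsaturated aldehyde lacking alpha hydrogens, in which soft enolisation occurs only at the thioimide (C7), the benzyl group shields one face of the Z-enolate and sets C7, the anti relation sets C6, and Me3SiCl traps the aldolate and turns the catalyst over.

Step 7
Reactants: 9 anti aldol adduct; 10 methyl phenyl sulfone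
Product: 12 open-chain (6S,7S) beta-keto sulfone, via (phenylsulfonyl)methyllithium 11 (not isolated)
Conditions: 10 (2.2 equiv), n-BuLi (2.1 equiv), THF, −78 °C; then 9, −78 °C; AcOH, −78 °C
Reagents that add atoms: n-butyllithium, [Li]CCCC (lithium kept only in 11)
Why: Claisen-type acylation of an alpha-sulfonyl carbanion by an active amide, in which the thioimide is far more electrophilic than the methyl ester, the second equivalent of 11 turns the product into its C9 enolate (this blocks over-addition and shields C7–H), and auxiliary 6 is recovered.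

Step 8
Reactants: 12 open-chain beta-keto sulfone
Product: 14 cis-lactone keto sulfone with free C3–OH, via dihydroxy ester 13 (not isolated)
Conditions: 48% aq HF, MeCN, 0 → 23 °C
Reagents that add atoms: none
Why: Cleavage of both silyl ethers is followed by spontaneous 5-exo-trig lactonisation of the gamma-hydroxy ester, and since the C6–O bond is not broken the anti aldol relation becomes the cis relation of C5 and C8 on the lactone.

Step 9
Reactants: 14 cis-lactone keto sulfone
Product: 15 lactone diol (C8–OH as epimers, C3–OH)
Conditions: NaBH4, CeCl3·7H2O, MeOH, −78 → −40 °C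
Reagents that add atoms: none
Why: Luche-type 1,2-reduction masks the acidic keto sulfone, which would otherwise add to the later C3 aldehyde (Knoevenagel) and dienone (Michael), while the lactone is inert at this temperature.

Step 10
Reactants: 15 lactone diol
Product: 16 C3,C8-bis(triethylsilyl) ether
Conditions: Et3SiCl (2.5 equiv), imidazole, CH2Cl2, 0 °C
Reagents that add atoms: chlorotriethylsilane, CC[Si](Cl)(CC)CC
Why: Standard silylation of both hydroxyl groups, done directly after step 9 so that free C8–OH cannot migrate the lactone from O6 to O8.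

Step 11
Reactants: 16 bis(triethylsilyl) ether
Product: 17 (4Z)-C3 enal with C8–OSiEt3
Conditions: (COCl)2, DMSO, CH2Cl2, −78 → −40 °C; Et3N, −78 → 0 °C
Reagents that add atoms: none
Why: Swern oxidation of silyl ethers, in which the activated sulfoxide cleaves and oxidises only the unhindered primary allylic triethylsilyl ether, the secondary one at C8 stays, and the short cold exposure to Et3N preserves the Z-enal.

Step 12
Reactants: 17 C3 enal; 18 diethyl (2-oxopropyl)phosphonate
Product: 19 (2E,4Z)-dienone (C1 methyl ketone)
Conditions: LiCl, i-Pr2NEt, MeCN, 0 → 23 °C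
Reagents that add atoms: none
Why: Horner–Wadsworth–Emmons olefination under Masamune–Roush conditions is E-selective for C2=C3 with a stabilised keto phosphonate and mild enough for the Z-enal and the lactone.

Step 13
Reactants: 19 dienone
Product: 20 trans-(2S,3R)-epoxy ketone
Conditions: La(Oi-Pr)3 (10 mol %), (R)-BINOL (10 mol %), Ph3As=O (10 mol %), t-BuOOH (decane), 4 Å MS, THF, 23 °C
Reagents that add atoms: tert-butyl hydroperoxide, CC(C)(C)OO
Why: Catalytic asymmetric Weitz–Scheffer-type epoxidation, in which the peroxide bound to the complex formed from La(Oi-Pr)3 and BINOL adds to C3 of the alkene next to the carbonyl and the (R)-ligand selects the face that gives the alpha-S, beta-R epoxy ketone whatever the remote centres.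

Step 14
Reactants: 20 epoxy ketone
Product: 21 trans-(2R,3R)-isopropenyl epoxide with C8–OSiEt3
Conditions: Ph3PCH3Br, KN(SiMe3)2, THF, 0 °C; then 20, −78 → 0 °C
Reagents that add atoms: methyltriphenylphosphonium bromide, C[P+](c1ccccc1)(c1ccccc1)c1ccccc1.[Br-]
Why: Wittig methylenation of an alpha,beta-epoxy ketone, in which the ylide reacts with the ketone much faster than with the lactone, and with C8 masked no acidic C–H flanks C7 (the descriptor at C2 changes by priority only).

Step 15
Reactants: 21 isopropenyl epoxide silyl ether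
Product: 22 isopropenyl epoxide beta-hydroxy sulfone
Conditions: Bu4NF, AcOH (1:1), THF, 0 °C
Reagents that add atoms: none
Why: Buffered fluoride cleaves the triethylsilyl ether under nearly neutral conditions that spare the acid-labile bis-allylic epoxide and avoid a free alkoxide that could migrate the lactone.

Step 16
Reactants: 22 beta-hydroxy sulfone
Product: 23 (2R,3R,6S,7S)-isopropenyl epoxide beta-keto sulfone
Conditions: Dess–Martin periodinane (1.2 equiv), NaHCO3, CH2Cl2, 0 → 23 °C
Reagents that add atoms: none
Why: Dess–Martin oxidation under bicarbonate buffer unveils the keto sulfone without acid or base, so the epoxide and the epimerisable C7 survive and both C8 epimers converge.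

Step 17
Reactants: 23 isopropenyl epoxide beta-keto sulfone
Product: 24 (1Z,4Z,3S,6S,7S)-ten-membered bis-allylic alcohol keto sulfone (C9 drawn 9R, labile)
Conditions: Pd2(dba)3·CHCl3 (5 mol %), P(Oi-Pr)3 (40 mol %), THF, 65 °C, slow addition of 23 (final 2 mM)
Reagents that add atoms: none
Why: Zerovalent palladium binds the unhindered C1=C10 alkene and ionises the allylic C2–O bond to a zwitterion (C10–C1–C2 allylpalladium cation, C3 alkoxide); the alkoxide then removes the acidic C9–H, so the carbanion exists only in a molecule that already carries the electrophile and no external base reaches C7 or the lactone. This is the neutral Tsuji–Trost alkylation of vinyl epoxides by tethered beta-keto sulfones, a reaction type already used for medium and large carbocycles. The ten-membered ring closes in the endo mode (all three allyl carbons become ring atoms) by attack of C9 on the CH2 terminus C10, whereas exo attack at C2 would give an eight-membered ring and is opposed by the substituent and the adjacent alkoxide. C3 keeps its C–O bond and hence its configuration, C2 becomes sp2, and the one new centre C9 equilibrates through its acidic hydrogen (thermodynamic control) and is deleted in step 19. The step needs ionisation at C2–O rather than at C3–O or the allylic lactone C6–O (secured by strain release and by the terminal alkene being the best ligand), C10 over C2 attack, and Z geometry at C1=C2; for the last, the C1 methyl group brings syn and anti allyl isomers close in energy, they exchange through the sigma complex at C2 faster than the slow closure, and the anti isomer leads to the less strained ring with two cis alkenes flanking C3. The cis lactone holds the C5 and C8 arms on one face and shortens the C9 to C10 distance, attack of C9 on C12 would need a strained oxanorbornane, and slow addition keeps oligomerisation down.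

Step 18
Reactants: 24 macrocyclic alcohol
Product: 25 C3 triethylsilyl ether of 24
Conditions: Et3SiCl, imidazole, CH2Cl2, 0 → 23 °C
Reagents that add atoms: chlorotriethylsilane, CC[Si](Cl)(CC)CC
Why: Standard silylation masks C3–OH so that only C8–OH is acylated in step 22.

Step 19
Reactants: 25 silylated keto sulfone
Product: 26 (3S,6S,7S)-C8 ketone without sulfonyl group
Conditions: SmI2 (2.5 equiv), THF–MeOH, −78 °C
Reagents that add atoms: none
Why: Reductive desulfonylation of an alpha-sulfonyl ketone by single-electron transfer forms the samarium enolate regiospecifically between C8 and C9, and methanol protonates it at C9, so C7 is not touched.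

Step 20
Reactants: 26 C8 ketone
Product: 27 (8R)-alcohol
Conditions: (S)-Me-CBS oxazaborolidine [(S)-1-methyl-3,3-diphenyltetrahydro-1H,3H-pyrrolo[1,2-c][1,3,2]oxazaborole] (0.5 equiv), catecholborane, toluene, −78 °C
Reagents that add atoms: none
Why: Corey–Bakshi–Shibata reduction, in which the branched C7 side acts as the large and C9H2 as the small substituent, so the (S)-catalyst should deliver hydride to the face that gives 8R, and catecholborane at low temperature leaves alkenes and lactone alone.

Step 21
Reactants: 27 (8R)-alcohol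
Product: 30 alpha-methylene lactone with free C8–OH, via Mannich base 28 (not isolated), via methiodide 29 (not isolated)
Conditions: LiN(i-Pr)2 (3 equiv), THF, −78 °C; CH2=NMe2+ I− (4 equiv), −78 → 0 °C; crude, MeI, THF, 23 °C; satd aq NaHCO3, CH2Cl2, 23 °C
Reagents that add atoms: dimethyl(methylidene)ammonium iodide, C=[N+](C)C.[I-]; iodomethane, CI (atoms kept only in 29)
Why: Lactone alpha-methylenation by Mannich reaction of the lithium enolate, quaternisation and Hofmann-type elimination, in which the first equivalent of base makes the C8 alkoxide, the enolised lactone can no longer be attacked by it, and the C11 centre of 28 vanishes in the elimination.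

Step 22
Reactants: 30 alpha-methylene lactone alcohol; 31 angelic acid
Product: 33 C8 angelate C3 silyl ether, via mixed anhydride 32 (not isolated)
Conditions: 31, 2,4,6-Cl3C6H2COCl, Et3N, toluene, 23 °C; then 30, 80 °C
Reagents that add atoms: 2,4,6-trichlorobenzoyl chloride, O=C(Cl)c1c(Cl)cc(Cl)cc1Cl (atoms kept only in 32)
Why: Yamaguchi-type mixed-anhydride esterification without nucleophilic catalyst is the standard way to transfer an angeloyl group without isomerisation to the tiglate, and C8 keeps its configuration because the C8–O bond is not broken.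

Step 23
Reactants: 33 angelate silyl ether
Product: 34 (1Z,4Z)-bis-allylic alcohol
Conditions: HF·pyridine, pyridine, THF, 0 °C
Reagents that add atoms: none
Why: Buffered HF·pyridine removes the triethylsilyl ether without ionising the bis-allylic alcohol or adding to the alpha-methylene lactone.

Step 24
Reactants: 34 bis-allylic alcohol
Product: 35 target (1S,2R,3R,6S,7R,8R)
Conditions: VO(acac)2 (5 mol %), t-BuOOH (decane, 1.2 equiv), CH2Cl2, 0 °C
Reagents that add atoms: tert-butyl hydroperoxide, CC(C)(C)OO
Why: VO(acac)2-catalysed hydroxyl-directed epoxidation, in which ring atom C4 must leave the plane of the Z C1=C2 alkene, C3–O sits at the small dihedral angle the vanadate needs and delivers oxygen syn to itself (as in medium-ring cis-allylic alcohols), setting 1S and 2R, while C4=C5 is deactivated by the allylic lactone oxygen and the conjugated alkenes are inert.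

Compound list
1 | citraconic anhydride (3-methylfuran-2,5-dione) | CC1=CC(=O)OC1=O | starting material
2 | 4-methylfuran-2(5H)-one | CC1=CC(=O)OC1 | intermediate
3 | (Z)-4-hydroxy-N-methoxy-N,3-dimethylbut-2-enamide | CON(C)C(=O)/C=C(/C)CO | intermediate
4 | (Z)-4-(tert-butyldimethylsilyloxy)-N-methoxy-N,3-dimethylbut-2-enamide | CON(C)C(=O)/C=C(/C)CO[Si](C)(C)C(C)(C)C | intermediate
5 | (Z)-4-(tert-butyldimethylsilyloxy)-3-methylbut-2-enal | O=C/C=C(/C)CO[Si](C)(C)C(C)(C)C | intermediate
6 | (S)-4-benzyl-1,3-thiazolidine-2-thione | S=C1N[C@@H](Cc2ccccc2)CS1 | starting material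
7 | methyl 4-chloro-4-oxobutanoate | COC(=O)CCC(=O)Cl | starting material
8 | methyl 4-[(4S)-4-benzyl-2-thioxo-1,3-thiazolidin-3-yl]-4-oxobutanoate | COC(=O)CCC(=O)N1C(=S)SC[C@@H]1Cc1ccccc1 | intermediate
9 | (6S,7S)-anti aldol adduct: C8 thioimide, C12 methyl ester, C6–OSiMe3, C3–OSi(t-Bu)Me2, 4Z | COC(=O)C[C@H](C(=O)N1C(=S)SC[C@@H]1Cc1ccccc1)[C@@H](O[Si](C)(C)C)/C=C(/C)CO[Si](C)(C)C(C)(C)C | intermediate
10 | methyl phenyl sulfone | CS(=O)(=O)c1ccccc1 | starting material
11 | (phenylsulfonyl)methyllithium | [Li]CS(=O)(=O)c1ccccc1 | intermediate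
12 | (6S,7S)-open-chain beta-keto sulfone: C8 ketone, C9–SO2Ph, C12 methyl ester, C6–OSiMe3, C3–OSi(t-Bu)Me2 | COC(=O)C[C@H](C(=O)CS(=O)(=O)c1ccccc1)[C@@H](O[Si](C)(C)C)/C=C(/C)CO[Si](C)(C)C(C)(C)C | intermediate
13 | (6S,7S)-dihydroxy ester keto sulfone | COC(=O)C[C@H](C(=O)CS(=O)(=O)c1ccccc1)[C@@H](O)/C=C(/C)CO | intermediate
14 | (6S,7S)-cis-lactone keto sulfone, C3–OH, 4Z | O=C1C[C@H](C(=O)CS(=O)(=O)c2ccccc2)[C@H](/C=C(/C)CO)O1 | intermediate
15 | cis-lactone diol, C8–OH (epimers), C9–SO2Ph, C3–OH | O=C1C[C@H](C(O)CS(=O)(=O)c2ccccc2)[C@H](/C=C(/C)CO)O1 | intermediate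
16 | C3,C8-bis(triethylsilyl) ether of 15 | O=C1C[C@H](C(CS(=O)(=O)c2ccccc2)O[Si](CC)(CC)CC)[C@H](/C=C(/C)CO[Si](CC)(CC)CC)O1 | intermediate
17 | (4Z)-C3 enal, C8–OSiEt3 | O=C1C[C@H](C(CS(=O)(=O)c2ccccc2)O[Si](CC)(CC)CC)[C@H](/C=C(/C)C=O)O1 | intermediate
18 | diethyl (2-oxopropyl)phosphonate | CCOP(=O)(CC(C)=O)OCC | starting material
19 | (2E,4Z)-dienone, C1 methyl ketone, C8–OSiEt3 | O=C1C[C@H](C(CS(=O)(=O)c2ccccc2)O[Si](CC)(CC)CC)[C@H](/C=C(/C)\C=C\C(C)=O)O1 | intermediate
20 | trans-(2S,3R)-epoxy ketone, C8–OSiEt3 | O=C1C[C@H](C(CS(=O)(=O)c2ccccc2)O[Si](CC)(CC)CC)[C@H](/C=C(/C)[C@H]2O[C@@H]2C(C)=O)O1 | intermediate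
21 | trans-(2R,3R)-isopropenyl epoxide, C8–OSiEt3 | O=C1C[C@H](C(CS(=O)(=O)c2ccccc2)O[Si](CC)(CC)CC)[C@H](/C=C(/C)[C@H]2O[C@@H]2C(C)=C)O1 | intermediate
22 | isopropenyl epoxide beta-hydroxy sulfone (C8 epimers) | O=C1C[C@H](C(O)CS(=O)(=O)c2ccccc2)[C@H](/C=C(/C)[C@H]2O[C@@H]2C(C)=C)O1 | intermediate
23 | (2R,3R,6S,7S)-isopropenyl epoxide beta-keto sulfone | O=C1C[C@H](C(=O)CS(=O)(=O)c2ccccc2)[C@H](/C=C(/C)[C@H]2O[C@@H]2C(C)=C)O1 | intermediate
24 | (1Z,4Z,3S,6S,7S,9R)-ten-membered bis-allylic alcohol keto sulfone, cis-fused lactone | O=C1O[C@H]2/C=C(/C)[C@@H](O)/C=C(/C)C[C@@H](S(=O)(=O)c3ccccc3)C(=O)[C@H]2C1 | intermediate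
25 | C3 triethylsilyl ether of 24 | O=C1O[C@H]2/C=C(/C)[C@@H](O[Si](CC)(CC)CC)/C=C(/C)C[C@@H](S(=O)(=O)c3ccccc3)C(=O)[C@H]2C1 | intermediate
26 | (3S,6S,7S)-C8 ketone, C3–OSiEt3 | O=C1O[C@H]2/C=C(/C)[C@@H](O[Si](CC)(CC)CC)/C=C(/C)CCC(=O)[C@H]2C1 | intermediate
27 | (3S,6S,7R,8R)-C8 alcohol, C3–OSiEt3 | O=C1O[C@H]2/C=C(/C)[C@@H](O[Si](CC)(CC)CC)/C=C(/C)CC[C@@H](O)[C@H]2C1 | intermediate
28 | C11-(dimethylaminomethyl) lactone (C11 epimers) | CN(C)CC1C(=O)O[C@H]2/C=C(/C)[C@@H](O[Si](CC)(CC)CC)/C=C(/C)CC[C@@H](O)[C@@H]12 | intermediate
29 | trimethylammonium iodide of 28 | C[N+](C)(C)CC1C(=O)O[C@H]2/C=C(/C)[C@@H](O[Si](CC)(CC)CC)/C=C(/C)CC[C@@H](O)[C@@H]12.[I-] | intermediate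
30 | alpha-methylene lactone, C8–OH (8R), C3–OSiEt3 | C=C1C(=O)O[C@H]2/C=C(/C)[C@@H](O[Si](CC)(CC)CC)/C=C(/C)CC[C@@H](O)[C@@H]12 | intermediate
31 | angelic acid ((Z)-2-methylbut-2-enoic acid) | C/C=C(/C)C(=O)O | starting material
32 | angelic 2,4,6-trichlorobenzoic anhydride | C/C=C(/C)C(=O)OC(=O)c1c(Cl)cc(Cl)cc1Cl | intermediate
33 | C8 angelate, C3–OSiEt3 | C=C1C(=O)O[C@H]2/C=C(/C)[C@@H](O[Si](CC)(CC)CC)/C=C(/C)CC[C@@H](OC(=O)/C(C)=C\C)[C@@H]12 | intermediate
34 | (1Z,4Z,3S,6S,7R,8R)-C8 angelate, C3–OH | C=C1C(=O)O[C@H]2/C=C(/C)[C@@H](O)/C=C(/C)CC[C@@H](OC(=O)/C(C)=C\C)[C@@H]12 | intermediate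
35 | CNP0500828.1, (1S,2R,3R,6S,7R,8R) | C=C1C(=O)O[C@H]2/C=C(/C)[C@@H](O)[C@H]3O[C@@]3(C)CC[C@@H](OC(=O)/C(C)=C\C)[C@@H]12 | target

Total step count: 24. Longest linear sequence: 23 steps (1–4 and 6–24, from citraconic anhydride).

Steps most likely to fail

Step 17. Three processes could defeat it:
- oligomerisation may outrun the slow ten-membered closure;
- hydride migration in the allylpalladium alkoxide may isomerise the epoxide to an enone;
- closure through the syn allyl isomer may erode control of the C1=C2 geometry.

The fallback sets the Z geometry in a reagent, still makes C9–C10 with the keto sulfone, and closes the ring at C2–C3. It sets out from 14 and comes back at 26. Keto sulfone 14 is C-alkylated at C9 (K2CO3, acetone, 23 °C) with (Z)-3-bromo-1-iodo-2-methylprop-1-ene F1 (from commercial (Z)-3-iodo-2-methylprop-2-en-1-ol and PBr3) to give the C9-alkylated vinyl iodide F2. SmI2 in THF–MeOH at −78 °C removes the sulfonyl group to give the iodo ketone alcohol F3, and MnO2 oxidises only the allylic alcohol to the iodo ketone enal F4. An intramolecular Nozaki–Hiyama–Kishi reaction (CrCl2, NiCl2 cat., DMSO–THF, high dilution), which is selective for the aldehyde over the ketone, joins C2 to C3 to give the macrocyclic hydroxy ketone F5. In this variant the C3 configuration rests on the conformation of the closing ring. Et3SiCl and imidazole then give 26.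

Step 6. Three processes could defeat it:
- the enal may isomerise Z to E through a silyl dienol ether under Et3N/Me3SiCl at room temperature;
- the anti to syn preference may be low;
- the ester-bearing side chain may weaken facial selectivity.

The fallback is a reagent-controlled boron aldol through a closed chair at low temperature. It sets out from 7 (with 5) and comes back at 12. Acid chloride 7 and 2-methylpropane-2-thiol (Et3N, CH2Cl2) give S-tert-butyl 4-methoxy-4-oxobutanethioate F6. Its E-enol borinate is formed at −78 °C with an enantiopure C2-symmetric trans-2,5-dimethylborolan-1-yl triflate and i-Pr2NEt, the enantiomer being chosen to match 6S,7S. The borinate adds to 5 through a Zimmerman–Traxler chair to give the anti aldol thioester F7. Me3SiCl and imidazole give its trimethylsilyl ether F8, and 11 (2.2 equiv, THF, −78 °C) displaces the thiolate to give 12.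

Step 24. Two processes could defeat it:
- facial selectivity may be poor in the flexible ring;
- oxygen may be transferred to C4=C5, which is also allylic to C3–OH.

The fallback is a halohydrin route, which puts the oxygen on the face opposite to the one an external electrophile attacks and needs no directing group. It sets out from 33 and comes back at 35. N-bromosuccinimide in aqueous THF at 0 °C attacks the more electron-rich C1=C2 alkene, and water opens the bromonium ion at tertiary C1 to give the C2-bromo C1-hydroxy compound F9. DBU in CH2Cl2 closes the oxirane with inversion at C2 to give the epoxide silyl ether F10, C3–O being blocked so that only O1 can displace bromide. HF·pyridine/pyridine then gives 35.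

Further compounds
F1 | step 17 | (Z)-3-bromo-1-iodo-2-methylprop-1-ene | I/C=C(/C)CBr
F2 | step 17 | C9-alkylated keto sulfone with Z-vinyl iodide (C9 epimers), C3–OH | O=C1C[C@H](C(=O)C(C/C(C)=C\I)S(=O)(=O)c2ccccc2)[C@H](/C=C(/C)CO)O1
F3 | step 17 | iodo ketone alcohol (sulfonyl group removed) | O=C1C[C@H](C(=O)CC/C(C)=C\I)[C@H](/C=C(/C)CO)O1
F4 | step 17 | iodo ketone enal | O=C1C[C@H](C(=O)CC/C(C)=C\I)[C@H](/C=C(/C)C=O)O1
F5 | step 17 | (1Z,4Z,3S,6S,7S)-macrocyclic hydroxy ketone | O=C1O[C@H]2/C=C(/C)[C@@H](O)/C=C(/C)CCC(=O)[C@H]2C1
F6 | step 6 | S-tert-butyl 4-methoxy-4-oxobutanethioate | COC(=O)CCC(=O)SC(C)(C)C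
F7 | step 6 | (6S,7S)-anti aldol thioester, C6–OH | COC(=O)C[C@H](C(=O)SC(C)(C)C)[C@@H](O)/C=C(/C)CO[Si](C)(C)C(C)(C)C
F8 | step 6 | trimethylsilyl ether of F7 | COC(=O)C[C@H](C(=O)SC(C)(C)C)[C@@H](O[Si](C)(C)C)/C=C(/C)CO[Si](C)(C)C(C)(C)C
F9 | step 24 | C2-bromo C1-hydroxy compound, C3–OSiEt3 | C=C1C(=O)O[C@H]2/C=C(/C)[C@@H](O[Si](CC)(CC)CC)[C@H](Br)[C@@](C)(O)CC[C@@H](OC(=O)/C(C)=C\C)[C@@H]12
F10 | step 24 | C3 triethylsilyl ether of the target | C=C1C(=O)O[C@H]2/C=C(/C)[C@@H](O[Si](CC)(CC)CC)[C@H]3O[C@@]3(C)CC[C@@H](OC(=O)/C(C)=C\C)[C@@H]12
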